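**Retrosynthetic overview**
1. Target 22 ⇐ desilylation of 21. The ten-membered ring and the γ-lactone come from open-chain bromo enal 19 by CrCl2-mediated intramolecular allylation (C6–C7 bond).
2. 19 ⇐ C7 aldehyde 15 (vinylalane addition, then SN2′ bromination), with the C9 acetate and C8 angelate already in place.
3. C8/C9 ⇐ Sharpless epoxidation of (2E,4Z)-dienol 10, then Ti(OiPr)4/AcOH opening at C9.
4. (Z)-C1=C10 ⇐ temporary dihydropyranone 5 (ring-closing metathesis of a methacrylate), opened through its lactol by a Wittig reaction.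
5. C3 ⇐ Brown allylation of ethyl (2E)-3-methyl-4-oxobut-2-enoate 1. Ring order: dihydropyranone (temporary), then ten-membered carbocycle, then γ-lactone.

Assumption: atom labels C1–C15 follow germacrane numbering (lactone O on C6, ring fusion C6/C7, angelate on C8, acetate on C9, OH on C3; target = 3S,6R,7S,8R,9S), and every reagent named in a Conditions line is bought, so 1 is the only numbered starting material.

**Step 1**
Reactants: 1 ethyl (2E)-3-methyl-4-oxobut-2-enoate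
Product: 3 ethyl (2E,4S)-4-hydroxy-3-methylhepta-2,6-dienoate, via borinate ester 2 (not isolated)
Conditions: dIpc2B(allyl) (1.3 equiv), Et2O, −78 °C; then HOCH2CH2NH2, rt
Reagents that add atoms: B-allyldiisopinocampheylborane from (+)-α-pinene, dIpc2B(allyl) (C=CCB([C@@H]1C[C@@H]2C[C@H]([C@H]1C)C2(C)C)[C@@H]1C[C@@H]2C[C@H]([C@H]1C)C2(C)C)
Why: Brown allylboration through a chair six-membered transition state; the (+)-α-pinene-derived reagent adds allyl to the Si face of the α-methyl enal and sets C3 as S, while the ester is inert at −78 °C.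

**Step 2**
Reactants: 3 ethyl (2E,4S)-4-hydroxy-3-methylhepta-2,6-dienoate
Product: 4 ethyl (2E,4S)-3-methyl-4-[(2-methylprop-2-enoyl)oxy]hepta-2,6-dienoate
Conditions: methacryloyl chloride, Et3N, DMAP (cat.), CH2Cl2, 0 °C to rt
Reagents that add atoms: methacryloyl chloride (CC(=C)C(=O)Cl)
Why: DMAP-catalysed acylation of the secondary alcohol; no stereocentre is touched.

**Step 3**
Reactants: 4 ethyl (2E,4S)-3-methyl-4-[(2-methylprop-2-enoyl)oxy]hepta-2,6-dienoate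
Product: 5 ethyl (2E)-3-[(2S)-5-methyl-6-oxo-3,6-dihydro-2H-pyran-2-yl]but-2-enoate
Conditions: second-generation Grubbs catalyst RuCl2(=CHPh)(PCy3)(H2IMes) (5 mol %), CH2Cl2 (0.01 M), 40 °C
Reagents that add atoms: none
Why: Ring-closing metathesis of the terminal olefin with the methacrylate gives the six-membered lactone, in which the new trisubstituted C1=C10 bond can only be cis (the later Z geometry); the hindered, electron-poor enoate does not take part.

**Step 4**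
Reactants: 5 ethyl (2E)-3-[(2S)-5-methyl-6-oxo-3,6-dihydro-2H-pyran-2-yl]but-2-enoate
Product: 6 (6S)-6-[(2E)-4-hydroxybut-2-en-2-yl]-3-methyl-5,6-dihydro-2H-pyran-2-ol (both anomers)
Conditions: iBu2AlH (4.5 equiv), CH2Cl2, −78 °C; aq. potassium sodium tartrate
Reagents that add atoms: none
Why: Hydride reduction; at −78 °C the lactone stops at the lactol (stable aluminium hemiacetal) and the conjugated ethyl ester is reduced 1,2 to the allylic alcohol.

**Step 5**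
Reactants: 6 (6S)-6-[(2E)-4-hydroxybut-2-en-2-yl]-3-methyl-5,6-dihydro-2H-pyran-2-ol
Product: 8 ethyl (2E,4Z,7S,8E)-7,10-dihydroxy-4,8-dimethyldeca-2,4,8-trienoate, via hydroxy enal 7 (not isolated)
Conditions: Ph3P=CHCO2Et (2.5 equiv), PhCO2H (cat.), toluene, 50 °C
Reagents that add atoms: ethyl (triphenylphosphoranylidene)acetate (CCOC(=O)C=P(c1ccccc1)(c1ccccc1)c1ccccc1)
Why: Wittig olefination of the ring-opened lactol; the stabilised ylide gives the E enoate and the Z C1=C10 olefin is carried over from the ring.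

**Step 6**
Reactants: 8 ethyl (2E,4Z,7S,8E)-7,10-dihydroxy-4,8-dimethyldeca-2,4,8-trienoate
Product: 9 ethyl (2E,4Z,7S,8E)-7,10-bis[(tert-butyldimethylsilyl)oxy]-4,8-dimethyldeca-2,4,8-trienoate
Conditions: TBSCl (2.5 equiv), imidazole, DMF, rt
Reagents that add atoms: tert-butyldimethylsilyl chloride (CC(C)(C)[Si](C)(C)Cl)
Why: Imidazole-promoted silylation of both hydroxyls (C3 and C6).

**Step 7**
Reactants: 9 ethyl (2E,4Z,7S,8E)-7,10-bis[(tert-butyldimethylsilyl)oxy]-4,8-dimethyldeca-2,4,8-trienoate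
Product: 10 (2E,4Z,7S,8E)-7,10-bis[(tert-butyldimethylsilyl)oxy]-4,8-dimethyldeca-2,4,8-trien-1-ol
Conditions: iBu2AlH (2.5 equiv), CH2Cl2, −78 °C; aq. potassium sodium tartrate
Reagents that add atoms: none
Why: 1,2-Reduction of the conjugated ester to the primary allylic alcohol without touching the diene geometry.

**Step 8**
Reactants: 10 (2E,4Z,7S,8E)-7,10-bis[(tert-butyldimethylsilyl)oxy]-4,8-dimethyldeca-2,4,8-trien-1-ol
Product: 11 [(2R,3R)-3-{(2Z,5S,6E)-5,8-bis[(tert-butyldimethylsilyl)oxy]-6-methylocta-2,6-dien-2-yl}oxiran-2-yl]methanol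
Conditions: Ti(OiPr)4 (10 mol %), D-(−)-diethyl tartrate (12 mol %), t-BuOOH (2 equiv), 4 Å molecular sieves, CH2Cl2, −20 °C
Reagents that add atoms: tert-butyl hydroperoxide (CC(C)(C)OO)
Why: Sharpless asymmetric epoxidation; only the olefin next to the free CH2OH reacts, and the D-(−)-tartrate catalyst delivers oxygen to the face that gives the (2R,3R)-epoxide (C8 R, C9 R).

**Step 9**
Reactants: 11 [(2R,3R)-3-{(2Z,5S,6E)-5,8-bis[(tert-butyldimethylsilyl)oxy]-6-methylocta-2,6-dien-2-yl}oxiran-2-yl]methanol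
Product: 12 (2R,3S,4Z,7S,8E)-7,10-bis[(tert-butyldimethylsilyl)oxy]-1,2-dihydroxy-4,8-dimethyldeca-4,8-dien-3-yl acetate
Conditions: Ti(OiPr)4 (1.5 equiv), AcOH (2 equiv), CH2Cl2, 0 °C to rt; aq. tartaric acid
Reagents that add atoms: acetic acid (CC(=O)O)
Why: Titanium-assisted regioselective opening of a 2,3-epoxy alcohol; acetate attacks the chelated epoxide at the distal, allylic C9 with inversion (C9 becomes S and carries the acetate), and C8 stays R.

**Step 10**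
Reactants: 12 (2R,3S,4Z,7S,8E)-7,10-bis[(tert-butyldimethylsilyl)oxy]-1,2-dihydroxy-4,8-dimethyldeca-4,8-dien-3-yl acetate
Product: 14 (2R,3S,4Z,7S,8E)-3-(acetyloxy)-7,10-bis[(tert-butyldimethylsilyl)oxy]-4,8-dimethyl-1-[(triethylsilyl)oxy]deca-4,8-dien-2-yl (2Z)-2-methylbut-2-enoate, via primary triethylsilyl ether 13 (not isolated)
Conditions: TESCl (1.05 equiv), Et3N, DMAP (cat.), CH2Cl2, −78 °C; then angelic acid/2,4,6-trichlorobenzoyl chloride/Et3N (premixed in toluene), DMAP, 0 °C to rt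
Reagents that add atoms: chlorotriethylsilane (CC[Si](CC)(CC)Cl); angelic acid, (2Z)-2-methylbut-2-enoic acid (C/C=C(/C)C(=O)O)
Why: Selective silylation of the primary hydroxyl, then Yamaguchi esterification of the remaining C8 hydroxyl through the mixed anhydride, which keeps the Z geometry of the angelate.

**Step 11**
Reactants: 14 (2R,3S,4Z,7S,8E)-3-(acetyloxy)-7,10-bis[(tert-butyldimethylsilyl)oxy]-4,8-dimethyl-1-[(triethylsilyl)oxy]deca-4,8-dien-2-yl (2Z)-2-methylbut-2-enoate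
Product: 15 (2S,3S,4Z,7S,8E)-3-(acetyloxy)-7,10-bis[(tert-butyldimethylsilyl)oxy]-4,8-dimethyl-1-oxodeca-4,8-dien-2-yl (2Z)-2-methylbut-2-enoate
Conditions: (COCl)2, DMSO, CH2Cl2, −78 to −40 °C; then iPr2NEt, −78 °C; pH 7 buffer
Reagents that add atoms: none
Why: Swern conditions cleave and oxidise a primary triethylsilyl ether directly to the aldehyde while the tert-butyldimethylsilyl ethers stay; the descriptor at C8 changes to S only because CHO now outranks C9.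

**Step 12**
Reactants: 15 (2S,3S,4Z,7S,8E)-3-(acetyloxy)-7,10-bis[(tert-butyldimethylsilyl)oxy]-4,8-dimethyl-1-oxodeca-4,8-dien-2-yl (2Z)-2-methylbut-2-enoate
Product: 16 methyl (4R,5S,6Z,9S,10E)-5-(acetyloxy)-9,12-bis[(tert-butyldimethylsilyl)oxy]-3-hydroxy-6,10-dimethyl-2-methylidene-4-{[(2Z)-2-methylbut-2-enoyl]oxy}dodeca-6,10-dienoate (both C3 epimers)
Conditions: iBu2AlH, N-methylmorpholine N-oxide, methyl propiolate, THF, 0 °C; then 15, 0 °C to rt
Reagents that add atoms: methyl propiolate (C#CC(=O)OC)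
Why: Vinylalumination, a non-basic Morita–Baylis–Hillman equivalent; the α-alanyl acrylate adds to the aldehyde, and the new carbinol centre (C7) is removed again in step 15, so its configuration does not matter.

**Step 13**
Reactants: 16 methyl (4R,5S,6Z,9S,10E)-5-(acetyloxy)-9,12-bis[(tert-butyldimethylsilyl)oxy]-3-hydroxy-6,10-dimethyl-2-methylidene-4-{[(2Z)-2-methylbut-2-enoyl]oxy}dodeca-6,10-dienoate
Product: 17 methyl (4R,5S,6Z,9S,10E)-5-(acetyloxy)-9-[(tert-butyldimethylsilyl)oxy]-3,12-dihydroxy-6,10-dimethyl-2-methylidene-4-{[(2Z)-2-methylbut-2-enoyl]oxy}dodeca-6,10-dienoate (both C3 epimers)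
Conditions: HF·pyridine, pyridine, THF, 0 °C
Reagents that add atoms: none
Why: Fluoride desilylation is much faster at the primary allylic silyl ether (C6) than at the hindered secondary one (C3).

**Step 14**
Reactants: 17 methyl (4R,5S,6Z,9S,10E)-5-(acetyloxy)-9-[(tert-butyldimethylsilyl)oxy]-3,12-dihydroxy-6,10-dimethyl-2-methylidene-4-{[(2Z)-2-methylbut-2-enoyl]oxy}dodeca-6,10-dienoate
Product: 18 methyl (4R,5S,6Z,9S,10E)-5-(acetyloxy)-9-[(tert-butyldimethylsilyl)oxy]-3-hydroxy-6,10-dimethyl-2-methylidene-4-{[(2Z)-2-methylbut-2-enoyl]oxy}-12-oxododeca-6,10-dienoate (both C3 epimers)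
Conditions: TEMPO (10 mol %), PhI(OAc)2 (1.2 equiv), CH2Cl2, rt
Reagents that add atoms: none
Why: Oxoammonium (TEMPO) oxidation is selective for the primary allylic alcohol and gives the E enal, leaving the secondary carbinol untouched.

**Step 15**
Reactants: 18 methyl (4R,5S,6Z,9S,10E)-5-(acetyloxy)-9-[(tert-butyldimethylsilyl)oxy]-3-hydroxy-6,10-dimethyl-2-methylidene-4-{[(2Z)-2-methylbut-2-enoyl]oxy}-12-oxododeca-6,10-dienoate
Product: 19 methyl (2Z,4R,5S,6Z,9S,10E)-5-(acetyloxy)-2-(bromomethyl)-9-[(tert-butyldimethylsilyl)oxy]-6,10-dimethyl-4-{[(2Z)-2-methylbut-2-enoyl]oxy}-12-oxododeca-2,6,10-trienoate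
Conditions: N-bromosuccinimide, Me2S, CH2Cl2, −20 to 0 °C
Reagents that add atoms: N-bromosuccinimide (O=C1CCC(=O)N1Br)
Why: Corey–Kim-type activation of the allylic alcohol followed by SN2′ attack of bromide gives the conjugated (Z)-2-(bromomethyl)enoate.

**Step 16**
Reactants: 19 methyl (2Z,4R,5S,6Z,9S,10E)-5-(acetyloxy)-2-(bromomethyl)-9-[(tert-butyldimethylsilyl)oxy]-6,10-dimethyl-4-{[(2Z)-2-methylbut-2-enoyl]oxy}-12-oxododeca-2,6,10-trienoate
Product: 21 (3aS,4R,5S,6Z,9S,10E,11aR)-5-(acetyloxy)-9-[(tert-butyldimethylsilyl)oxy]-6,10-dimethyl-3-methylidene-2-oxo-2,3,3a,4,5,8,9,11a-octahydrocyclodeca[b]furan-4-yl (2Z)-2-methylbut-2-enoate, via cyclodecadienyl hydroxy ester 20 (not isolated)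
Conditions: CrCl2 (10 equiv), DMF/THF, rt, slow addition of 19 (final 0.002 M); then PPTS (cat.), CH2Cl2, rt
Reagents that add atoms: none
Why: Intramolecular Nozaki–Hiyama (chromium Barbier) allylation: CrCl2 (divalent chromium) converts the allylic bromide into an allylchromium species that adds through C7 to the enal inside the forming ten-membered ring, the aldehyde approaching anti to the C8–O bond (C8–H eclipsing the olefin) and giving the trans C6/C7 relationship typical of such ring closures with a 1(10)-Z olefin (6R,7S), after which the C6 alkoxide closes the γ-lactone on the methyl ester.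

**Step 17**
Reactants: 21 (3aS,4R,5S,6Z,9S,10E,11aR)-5-(acetyloxy)-9-[(tert-butyldimethylsilyl)oxy]-6,10-dimethyl-3-methylidene-2-oxo-2,3,3a,4,5,8,9,11a-octahydrocyclodeca[b]furan-4-yl (2Z)-2-methylbut-2-enoate
Product: 22 (3aS,4R,5S,6Z,9S,10E,11aR)-5-(acetyloxy)-9-hydroxy-6,10-dimethyl-3-methylidene-2-oxo-2,3,3a,4,5,8,9,11a-octahydrocyclodeca[b]furan-4-yl (2Z)-2-methylbut-2-enoate (CNP0265116.1)
Conditions: HF·pyridine, THF, 0 °C to rt
Reagents that add atoms: none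
Why: Acidic fluoride desilylation of the secondary allylic silyl ether, mild enough for the α-methylene lactone, the angelate and the acetate.

**Compound list**
1 | ethyl (2E)-3-methyl-4-oxobut-2-enoate | CCOC(=O)/C=C(\C)C=O | starting material
2 | diisopinocampheylborinate ester of 3 (not isolated) | CCOC(=O)/C=C(\C)[C@@H](OB([C@@H]1C[C@@H]2C[C@H]([C@H]1C)C2(C)C)[C@@H]1C[C@@H]2C[C@H]([C@H]1C)C2(C)C)CC=C | intermediate
3 | ethyl (2E,4S)-4-hydroxy-3-methylhepta-2,6-dienoate | CCOC(=O)/C=C(\C)[C@@H](O)CC=C | intermediate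
4 | ethyl (2E,4S)-3-methyl-4-[(2-methylprop-2-enoyl)oxy]hepta-2,6-dienoate | CCOC(=O)/C=C(\C)[C@@H](OC(=O)C(C)=C)CC=C | intermediate
5 | ethyl (2E)-3-[(2S)-5-methyl-6-oxo-3,6-dihydro-2H-pyran-2-yl]but-2-enoate | CCOC(=O)/C=C(\C)[C@@H]1CC=C(C)C(=O)O1 | intermediate
6 | (6S)-6-[(2E)-4-hydroxybut-2-en-2-yl]-3-methyl-5,6-dihydro-2H-pyran-2-ol (both anomers) | OC/C=C(\C)[C@@H]1CC=C(C)C(O)O1 | intermediate
7 | (2Z,5S,6E)-5,8-dihydroxy-2,6-dimethylocta-2,6-dienal (open form of 6, not isolated) | OC/C=C(\C)[C@@H](O)C/C=C(/C)C=O | intermediate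
8 | ethyl (2E,4Z,7S,8E)-7,10-dihydroxy-4,8-dimethyldeca-2,4,8-trienoate | OC/C=C(\C)[C@@H](O)C/C=C(/C)\C=C\C(=O)OCC | intermediate
9 | ethyl (2E,4Z,7S,8E)-7,10-bis[(tert-butyldimethylsilyl)oxy]-4,8-dimethyldeca-2,4,8-trienoate | CC(C)(C)[Si](C)(C)OC/C=C(\C)[C@@H](O[Si](C)(C)C(C)(C)C)C/C=C(/C)\C=C\C(=O)OCC | intermediate
10 | (2E,4Z,7S,8E)-7,10-bis[(tert-butyldimethylsilyl)oxy]-4,8-dimethyldeca-2,4,8-trien-1-ol | CC(C)(C)[Si](C)(C)OC/C=C(\C)[C@@H](O[Si](C)(C)C(C)(C)C)C/C=C(/C)\C=C\CO | intermediate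
11 | [(2R,3R)-3-{(2Z,5S,6E)-5,8-bis[(tert-butyldimethylsilyl)oxy]-6-methylocta-2,6-dien-2-yl}oxiran-2-yl]methanol | CC(C)(C)[Si](C)(C)OC/C=C(\C)[C@@H](O[Si](C)(C)C(C)(C)C)C/C=C(/C)[C@H]1O[C@@H]1CO | intermediate
12 | (2R,3S,4Z,7S,8E)-7,10-bis[(tert-butyldimethylsilyl)oxy]-1,2-dihydroxy-4,8-dimethyldeca-4,8-dien-3-yl acetate | CC(C)(C)[Si](C)(C)OC/C=C(\C)[C@@H](O[Si](C)(C)C(C)(C)C)C/C=C(/C)[C@H](OC(C)=O)[C@H](O)CO | intermediate
13 | (2R,3S,4Z,7S,8E)-7,10-bis[(tert-butyldimethylsilyl)oxy]-2-hydroxy-4,8-dimethyl-1-[(triethylsilyl)oxy]deca-4,8-dien-3-yl acetate (not isolated) | CC(C)(C)[Si](C)(C)OC/C=C(\C)[C@@H](O[Si](C)(C)C(C)(C)C)C/C=C(/C)[C@H](OC(C)=O)[C@H](O)CO[Si](CC)(CC)CC | intermediate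
14 | (2R,3S,4Z,7S,8E)-3-(acetyloxy)-7,10-bis[(tert-butyldimethylsilyl)oxy]-4,8-dimethyl-1-[(triethylsilyl)oxy]deca-4,8-dien-2-yl (2Z)-2-methylbut-2-enoate | CC(C)(C)[Si](C)(C)OC/C=C(\C)[C@@H](O[Si](C)(C)C(C)(C)C)C/C=C(/C)[C@H](OC(C)=O)[C@H](OC(=O)/C(C)=C\C)CO[Si](CC)(CC)CC | intermediate
15 | (2S,3S,4Z,7S,8E)-3-(acetyloxy)-7,10-bis[(tert-butyldimethylsilyl)oxy]-4,8-dimethyl-1-oxodeca-4,8-dien-2-yl (2Z)-2-methylbut-2-enoate | CC(C)(C)[Si](C)(C)OC/C=C(\C)[C@@H](O[Si](C)(C)C(C)(C)C)C/C=C(/C)[C@H](OC(C)=O)[C@H](OC(=O)/C(C)=C\C)C=O | intermediate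
16 | methyl (4R,5S,6Z,9S,10E)-5-(acetyloxy)-9,12-bis[(tert-butyldimethylsilyl)oxy]-3-hydroxy-6,10-dimethyl-2-methylidene-4-{[(2Z)-2-methylbut-2-enoyl]oxy}dodeca-6,10-dienoate (both C3 epimers) | CC(C)(C)[Si](C)(C)OC/C=C(\C)[C@@H](O[Si](C)(C)C(C)(C)C)C/C=C(/C)[C@H](OC(C)=O)[C@H](OC(=O)/C(C)=C\C)C(O)C(=C)C(=O)OC | intermediate
17 | methyl (4R,5S,6Z,9S,10E)-5-(acetyloxy)-9-[(tert-butyldimethylsilyl)oxy]-3,12-dihydroxy-6,10-dimethyl-2-methylidene-4-{[(2Z)-2-methylbut-2-enoyl]oxy}dodeca-6,10-dienoate (both C3 epimers) | OC/C=C(\C)[C@@H](O[Si](C)(C)C(C)(C)C)C/C=C(/C)[C@H](OC(C)=O)[C@H](OC(=O)/C(C)=C\C)C(O)C(=C)C(=O)OC | intermediate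
18 | methyl (4R,5S,6Z,9S,10E)-5-(acetyloxy)-9-[(tert-butyldimethylsilyl)oxy]-3-hydroxy-6,10-dimethyl-2-methylidene-4-{[(2Z)-2-methylbut-2-enoyl]oxy}-12-oxododeca-6,10-dienoate (both C3 epimers) | O=C/C=C(\C)[C@@H](O[Si](C)(C)C(C)(C)C)C/C=C(/C)[C@H](OC(C)=O)[C@H](OC(=O)/C(C)=C\C)C(O)C(=C)C(=O)OC | intermediate
19 | methyl (2Z,4R,5S,6Z,9S,10E)-5-(acetyloxy)-2-(bromomethyl)-9-[(tert-butyldimethylsilyl)oxy]-6,10-dimethyl-4-{[(2Z)-2-methylbut-2-enoyl]oxy}-12-oxododeca-2,6,10-trienoate | O=C/C=C(\C)[C@@H](O[Si](C)(C)C(C)(C)C)C/C=C(/C)[C@H](OC(C)=O)[C@H](OC(=O)/C(C)=C\C)/C=C(\CBr)C(=O)OC | intermediate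
20 | methyl 2-[(1S,2R,3E,5S,7Z,9S,10R)-9-(acetyloxy)-5-[(tert-butyldimethylsilyl)oxy]-2-hydroxy-4,8-dimethyl-10-{[(2Z)-2-methylbut-2-enoyl]oxy}cyclodeca-3,7-dien-1-yl]prop-2-enoate (not isolated) | O[C@@H]1/C=C(\C)[C@@H](O[Si](C)(C)C(C)(C)C)C/C=C(/C)[C@H](OC(C)=O)[C@H](OC(=O)/C(C)=C\C)[C@H]1C(=C)C(=O)OC | intermediate
21 | (3aS,4R,5S,6Z,9S,10E,11aR)-5-(acetyloxy)-9-[(tert-butyldimethylsilyl)oxy]-6,10-dimethyl-3-methylidene-2-oxo-2,3,3a,4,5,8,9,11a-octahydrocyclodeca[b]furan-4-yl (2Z)-2-methylbut-2-enoate | C=C1C(=O)O[C@@H]2/C=C(\C)[C@@H](O[Si](C)(C)C(C)(C)C)C/C=C(/C)[C@H](OC(C)=O)[C@H](OC(=O)/C(C)=C\C)[C@@H]12 | intermediate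
22 | (3aS,4R,5S,6Z,9S,10E,11aR)-5-(acetyloxy)-9-hydroxy-6,10-dimethyl-3-methylidene-2-oxo-2,3,3a,4,5,8,9,11a-octahydrocyclodeca[b]furan-4-yl (2Z)-2-methylbut-2-enoate | C=C1C(=O)O[C@@H]2/C=C(\C)[C@@H](O)C/C=C(/C)[C@H](OC(C)=O)[C@H](OC(=O)/C(C)=C\C)[C@@H]12 | target

**Step count and risks**
Total step count: 17. Longest linear sequence: 17 (the route is fully linear from 1).

The three steps most likely to fail:

Step 5 (Wittig reaction on the lactol). The open-chain (Z)-2-methyl enal 7 can isomerise to the E enal before it is trapped, and the free C3 hydroxyl can add back to the dienoate in an oxa-Michael reaction. The fallback builds the Z olefin as a vinyl iodide instead and sets out from 3. Silylation (TBSCl, imidazole, DMF) gives ethyl (2E,4S)-4-[(tert-butyldimethylsilyl)oxy]-3-methylhepta-2,6-dienoate F1. Ozonolysis of the terminal olefin (O3, CH2Cl2, −78 °C; PPh3), which spares the electron-poor enoate, gives ethyl (2E,4S)-4-[(tert-butyldimethylsilyl)oxy]-3-methyl-6-oxohex-2-enoate F2. Stork–Zhao olefination with Ph3P=C(I)CH3 (from ethyltriphenylphosphonium iodide, n-BuLi, I2 and NaN(SiMe3)2; THF, −78 °C) gives ethyl (2E,4S,6Z)-4-[(tert-butyldimethylsilyl)oxy]-7-iodo-3-methylocta-2,6-dienoate F3. Reduction with iBu2AlH gives (2E,4S,6Z)-4-[(tert-butyldimethylsilyl)oxy]-7-iodo-3-methylocta-2,6-dien-1-ol F4, and a second silylation gives (2E,4S,6Z)-1,4-bis[(tert-butyldimethylsilyl)oxy]-7-iodo-3-methylocta-2,6-diene F5. Stille coupling of F5 with (E)-3-(tributylstannyl)prop-2-en-1-ol (Pd(PPh3)4, CuI, DMF) proceeds with retention at both olefins and comes back to the route at 10.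

Step 12 (vinylalane addition to aldehyde 15). The aldehyde carries an α-angelate and a β-acetate, so it can lose acetic acid by β-elimination, and the aluminium alkoxide formed can trigger acyl migration from O8. The fallback sets out from 15 and makes the same adduct by aldol reaction and selenoxide elimination. The lithium enolate of methyl 3-(phenylselanyl)propanoate (LiN(iPr)2, THF, −78 °C) adds to 15 within minutes to give methyl (4R,5S,6Z,9S,10E)-5-(acetyloxy)-9,12-bis[(tert-butyldimethylsilyl)oxy]-3-hydroxy-6,10-dimethyl-4-{[(2Z)-2-methylbut-2-enoyl]oxy}-2-[(phenylselanyl)methyl]dodeca-6,10-dienoate F6. Oxidation with H2O2 (pyridine, CH2Cl2, 0 °C) and syn-elimination of the selenoxide comes back to the route at 16.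

Step 16 (chromium-mediated ring closure). This is the least certain step. The ten-membered ring may close slowly against oligomerisation, the allylchromium species can lose the C8 angelate by 1,4-elimination, and the facial selectivity at C6/C7 rests on conformational control within the forming ring rather than on a reagent. The fallback sets out from 18 and uses an allylic acetate with palladium-catalysed umpolung instead of a bromide with stoichiometric chromium. Acetylation (Ac2O, DMAP cat., CH2Cl2, 0 °C) gives methyl (4S,5S,6Z,9S,10E)-3,5-bis(acetyloxy)-9-[(tert-butyldimethylsilyl)oxy]-6,10-dimethyl-2-methylidene-4-{[(2Z)-2-methylbut-2-enoyl]oxy}-12-oxododeca-6,10-dienoate F7. Slow addition of F7 to Pd(PPh3)4 (zerovalent palladium, 5 mol %) and InI in THF forms a π-allylpalladium species that is reduced to an allylindium, which adds to the enal under milder, less reducing conditions. Lactonisation with PPTS then comes back to the route at 21.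

**Further compounds**
F1 | step 5 | ethyl (2E,4S)-4-[(tert-butyldimethylsilyl)oxy]-3-methylhepta-2,6-dienoate | CCOC(=O)/C=C(\C)[C@@H](O[Si](C)(C)C(C)(C)C)CC=C
F2 | step 5 | ethyl (2E,4S)-4-[(tert-butyldimethylsilyl)oxy]-3-methyl-6-oxohex-2-enoate | CCOC(=O)/C=C(\C)[C@@H](O[Si](C)(C)C(C)(C)C)CC=O
F3 | step 5 | ethyl (2E,4S,6Z)-4-[(tert-butyldimethylsilyl)oxy]-7-iodo-3-methylocta-2,6-dienoate | CCOC(=O)/C=C(\C)[C@@H](O[Si](C)(C)C(C)(C)C)C/C=C(/C)I
F4 | step 5 | (2E,4S,6Z)-4-[(tert-butyldimethylsilyl)oxy]-7-iodo-3-methylocta-2,6-dien-1-ol | OC/C=C(\C)[C@@H](O[Si](C)(C)C(C)(C)C)C/C=C(/C)I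
F5 | step 5 | (2E,4S,6Z)-1,4-bis[(tert-butyldimethylsilyl)oxy]-7-iodo-3-methylocta-2,6-diene | CC(C)(C)[Si](C)(C)OC/C=C(\C)[C@@H](O[Si](C)(C)C(C)(C)C)C/C=C(/C)I
F6 | step 12 | methyl (4R,5S,6Z,9S,10E)-5-(acetyloxy)-9,12-bis[(tert-butyldimethylsilyl)oxy]-3-hydroxy-6,10-dimethyl-4-{[(2Z)-2-methylbut-2-enoyl]oxy}-2-[(phenylselanyl)methyl]dodeca-6,10-dienoate (epimers at C2 and C3) | CC(C)(C)[Si](C)(C)OC/C=C(\C)[C@@H](O[Si](C)(C)C(C)(C)C)C/C=C(/C)[C@H](OC(C)=O)[C@H](OC(=O)/C(C)=C\C)C(O)C(C[Se]c1ccccc1)C(=O)OC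
F7 | step 16 | methyl (4S,5S,6Z,9S,10E)-3,5-bis(acetyloxy)-9-[(tert-butyldimethylsilyl)oxy]-6,10-dimethyl-2-methylidene-4-{[(2Z)-2-methylbut-2-enoyl]oxy}-12-oxododeca-6,10-dienoate (both C3 epimers) | O=C/C=C(\C)[C@@H](O[Si](C)(C)C(C)(C)C)C/C=C(/C)[C@H](OC(C)=O)[C@H](OC(=O)/C(C)=C\C)C(OC(C)=O)C(=C)C(=O)OC
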